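**Plan**

- Retrosynthesis: the C3 aldehyde goes back to a C3 methyl ester and the hydroxypropyl chain to a methyl propanoate. The furan O1–C2 bond is then cut and the C3 ester is folded onto the phenol oxygen, which gives an isoaurone. Its exocyclic C3=CH–aryl bond is cut (Knoevenagel), then the ring A–CH2 bond (glyoxylic acid on the phenol).
- Feature used: the furan unit O1–C2(aryl)=C3(–C=O) fused to ring A holds the same atoms as the lactone unit O1–C(=O)–C3(=CH–aryl) of a 3-arylidenebenzofuran-2(3H)-one. The lactone carbonyl becomes the exocyclic carbon on C3 and the arylidene carbon becomes C2.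
- Forward: ring A is bought as dihydroferulic acid. The lactone ring is closed first (steps 1–3), the guaiacyl ring is joined by condensation with MOM-vanillin (steps 4–5), and the aromatic furan ring arises in step 6 when methoxide opens the lactone and iodine closes O1–C2.
- Finish: both esters are reduced, only the benzofuran-3-ylmethanol is oxidised by MnO2, and the MOM group is removed.
- Stereochemistry: the target has no stereocentre. The racemic carbinol of step 1 is removed in step 2 and the alkene geometry of the isoaurone is erased in step 6.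

Key step: step 6

Remark: the hydroxypropyl chain is carried as its methyl propanoate because a free primary alcohol would open the aryl lactone and a silyl ether would not survive the acidic deoxygenation; glyoxylic acid is used as its 50% aqueous solution.

**Route**

Step 1
Reactants: 1 dihydroferulic acid [3-(4-hydroxy-3-methoxyphenyl)propanoic acid]; 2 glyoxylic acid
Product: 3 2-[5-(2-carboxyethyl)-2-hydroxy-3-methoxyphenyl]-2-hydroxyacetic acid (racemic)
Conditions: 50% aq. glyoxylic acid (1.5 equiv), NaOH (4.5 equiv), H2O, 0 °C to rt, 48 h; then HCl to pH 1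
Reagents that add atoms: none
Why: Hydroxyalkylation of a phenoxide by glyoxylate (Lederer–Manasse-type electrophilic aromatic substitution) should go to the only free ortho carbon because the para position carries the chain and the other ortho position carries OMe; the new carbinol centre forms racemic and is removed in step 2.

Step 2
Reactants: 3 2-[5-(2-carboxyethyl)-2-hydroxy-3-methoxyphenyl]-2-hydroxyacetic acid
Product: 5 methyl 3-[4-hydroxy-3-methoxy-5-(2-methoxy-2-oxoethyl)phenyl]propanoate, via hydroxy diacid 4 (not isolated)
Conditions: H2 (4 bar), 10% Pd/C, AcOH, H2SO4 (cat.), 60 °C; filter, evaporate; then MeOH, H2SO4 (cat.), reflux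
Reagents that add atoms: methanol, CO
Why: Acid-assisted benzylic hydrogenolysis of the carbinol C–O bond, eased by the ortho-hydroxy group, should be followed by Fischer esterification of both acids in methanol, which also reopens any lactone formed on the way.

Step 3
Reactants: 5 methyl 3-[4-hydroxy-3-methoxy-5-(2-methoxy-2-oxoethyl)phenyl]propanoate
Product: 6 methyl 3-(7-methoxy-2-oxo-2,3-dihydro-1-benzofuran-5-yl)propanoate
Conditions: TsOH·H2O (5 mol %), toluene, reflux with distillation of MeOH, N2
Reagents that add atoms: none
Why: Acid-catalysed intramolecular transesterification (lactonisation) of a 2-hydroxyarylacetate to the five-membered benzofuran-2(3H)-one is driven by removal of methanol, and the propanoate ester cannot reach the phenol.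

Step 4
Reactants: 7 vanillin
Product: 8 3-methoxy-4-(methoxymethoxy)benzaldehyde
Conditions: MOMCl (1.3 equiv), iPr2NEt (1.6 equiv), CH2Cl2, 0 °C to rt
Reagents that add atoms: chloromethyl methyl ether (MOMCl), COCCl
Why: Standard O-alkylation of a phenol to its methoxymethyl ether, which masks the phenol against base, iodine, hydride and MnO2 in the later steps.

Step 5
Reactants: 6 methyl 3-(7-methoxy-2-oxo-2,3-dihydro-1-benzofuran-5-yl)propanoate; 8 3-methoxy-4-(methoxymethoxy)benzaldehyde
Product: 9 methyl 3-{(3E)-7-methoxy-3-[3-methoxy-4-(methoxymethoxy)benzylidene]-2-oxo-2,3-dihydro-1-benzofuran-5-yl}propanoate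
Conditions: piperidine (0.2 equiv), AcOH (0.2 equiv), 4 Å MS, toluene, 80 °C, N2
Reagents that add atoms: none
Why: Knoevenagel condensation of the acidic C3 methylene of a benzofuran-2(3H)-one with an aromatic aldehyde is the usual entry to isoaurones and should give mainly the E alkene, whose geometry is not needed later.

Step 6
Reactants: 9 methyl 3-{(3E)-7-methoxy-3-[3-methoxy-4-(methoxymethoxy)benzylidene]-2-oxo-2,3-dihydro-1-benzofuran-5-yl}propanoate
Product: 11 methyl 7-methoxy-2-[3-methoxy-4-(methoxymethoxy)phenyl]-5-(3-methoxy-3-oxopropyl)-1-benzofuran-3-carboxylate, via hydroxy cinnamate 10 (not isolated)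
Conditions: NaOMe (1.2 equiv), MeOH–THF (1:4), 0 °C to rt; then K2CO3 (3 equiv), I2 (2.5 equiv), rt to 45 °C; aq. Na2S2O3
Reagents that add atoms: sodium methoxide (NaOMe), C[O-].[Na+]
Why: Methoxide cleaves the aryl ester bond of the lactone, so the former lactone carbonyl becomes the C3 methyl ester and the phenoxide of 10 is set free; iodine then polarises the Cα=Cβ bond, whose β-carbon is benzylic to the 4-(methoxymethoxy)aryl ring, the phenoxide oxygen attacks that carbon to form O1–C2, and loss of HI from the 3-iodo-2,3-dihydrobenzofuran-3-carboxylate (the same iodide results if oxa-Michael addition precedes iodination of the ester enolate) aromatises the furan. The closest known reaction type is the I2/K2CO3 oxidative cyclisation of 2-hydroxystilbenes to 2-arylbenzofurans, together with the oxidative cycloetherification of α-(2-hydroxyaryl)cinnamic acids to 2-arylbenzofuran-3-carboxylic acids. The furan ring closes in a 5-endo-trig mode with respect to the alkene, the attack being on a cation-like benzylic carbon once iodine is bound. No stereocentre is formed, and because the phenol ring sits on the α-carbon both alkene geometries can close. The step needs O-attack at the arylidene carbon instead of re-lactonisation and needs iodine to spare the arenes: re-closure on the ester is reversible under methoxide while aromatisation is not, the phenoxide has both ortho positions and its para position substituted so ring iodination has no site, and the MOM ether keeps the second phenol masked.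

Step 7
Reactants: 11 methyl 7-methoxy-2-[3-methoxy-4-(methoxymethoxy)phenyl]-5-(3-methoxy-3-oxopropyl)-1-benzofuran-3-carboxylate
Product: 12 3-{3-(hydroxymethyl)-7-methoxy-2-[3-methoxy-4-(methoxymethoxy)phenyl]-1-benzofuran-5-yl}propan-1-ol
Conditions: LiAlH4 (3 equiv), THF, 0 °C; then H2O, aq. NaOH (Fieser work-up)
Reagents that add atoms: none
Why: Hydride reduction of both methyl esters to primary alcohols is routine, and the MOM acetal, the aryl ethers and the benzofuran are inert to LiAlH4.

Step 8
Reactants: 12 3-{3-(hydroxymethyl)-7-methoxy-2-[3-methoxy-4-(methoxymethoxy)phenyl]-1-benzofuran-5-yl}propan-1-ol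
Product: 13 5-(3-hydroxypropyl)-7-methoxy-2-[3-methoxy-4-(methoxymethoxy)phenyl]-1-benzofuran-3-carbaldehyde
Conditions: activated MnO2 (15 equiv), CH2Cl2, rt
Reagents that add atoms: none
Why: Activated MnO2 oxidises benzylic-type alcohols such as the benzofuran-3-ylmethanol chemoselectively and should leave the saturated primary alcohol untouched.

Step 9
Reactants: 13 5-(3-hydroxypropyl)-7-methoxy-2-[3-methoxy-4-(methoxymethoxy)phenyl]-1-benzofuran-3-carbaldehyde
Product: 14 2-(4-hydroxy-3-methoxyphenyl)-5-(3-hydroxypropyl)-7-methoxy-1-benzofuran-3-carbaldehyde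
Conditions: 3 M aq. HCl, THF, 50 °C
Reagents that add atoms: none
Why: Acid hydrolysis of the aryl MOM acetal in aqueous THF frees the phenol without acetalising the aldehyde, and the methyl ethers and the benzofuran are stable to dilute HCl.

**Compound list**

1 | dihydroferulic acid, 3-(4-hydroxy-3-methoxyphenyl)propanoic acid | COc1cc(CCC(=O)O)ccc1O | starting material
2 | glyoxylic acid | O=CC(=O)O | starting material
3 | 2-[5-(2-carboxyethyl)-2-hydroxy-3-methoxyphenyl]-2-hydroxyacetic acid (racemic) | O=C(O)CCc1cc(OC)c(O)c(C(O)C(=O)O)c1 | intermediate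
4 | 3-[3-(carboxymethyl)-4-hydroxy-5-methoxyphenyl]propanoic acid (hydroxy diacid) | O=C(O)CCc1cc(OC)c(O)c(CC(=O)O)c1 | intermediate (not isolated)
5 | methyl 3-[4-hydroxy-3-methoxy-5-(2-methoxy-2-oxoethyl)phenyl]propanoate | COC(=O)CCc1cc(OC)c(O)c(CC(=O)OC)c1 | intermediate
6 | methyl 3-(7-methoxy-2-oxo-2,3-dihydro-1-benzofuran-5-yl)propanoate | COC(=O)CCc1cc(OC)c2OC(=O)Cc2c1 | intermediate
7 | vanillin | COc1cc(C=O)ccc1O | starting material
8 | 3-methoxy-4-(methoxymethoxy)benzaldehyde | COCOc1ccc(C=O)cc1OC | intermediate
9 | methyl 3-{(3E)-7-methoxy-3-[3-methoxy-4-(methoxymethoxy)benzylidene]-2-oxo-2,3-dihydro-1-benzofuran-5-yl}propanoate (isoaurone) | COC(=O)CCc1cc(OC)c2OC(=O)/C(=C/c3ccc(OCOC)c(OC)c3)c2c1 | intermediate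
10 | methyl (2E)-2-[2-hydroxy-3-methoxy-5-(3-methoxy-3-oxopropyl)phenyl]-3-[3-methoxy-4-(methoxymethoxy)phenyl]prop-2-enoate (hydroxy cinnamate, formed as its sodium phenoxide) | COC(=O)CCc1cc(OC)c(O)c(c1)/C(C(=O)OC)=C\c1ccc(OCOC)c(OC)c1 | intermediate (not isolated)
11 | methyl 7-methoxy-2-[3-methoxy-4-(methoxymethoxy)phenyl]-5-(3-methoxy-3-oxopropyl)-1-benzofuran-3-carboxylate | COC(=O)CCc1cc(OC)c2oc(-c3ccc(OCOC)c(OC)c3)c(C(=O)OC)c2c1 | intermediate
12 | 3-{3-(hydroxymethyl)-7-methoxy-2-[3-methoxy-4-(methoxymethoxy)phenyl]-1-benzofuran-5-yl}propan-1-ol | OCCCc1cc(OC)c2oc(-c3ccc(OCOC)c(OC)c3)c(CO)c2c1 | intermediate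
13 | 5-(3-hydroxypropyl)-7-methoxy-2-[3-methoxy-4-(methoxymethoxy)phenyl]-1-benzofuran-3-carbaldehyde | OCCCc1cc(OC)c2oc(-c3ccc(OCOC)c(OC)c3)c(C=O)c2c1 | intermediate
14 | 2-(4-hydroxy-3-methoxyphenyl)-5-(3-hydroxypropyl)-7-methoxy-1-benzofuran-3-carbaldehyde | COc1cc(-c2oc3c(OC)cc(CCCO)cc3c2C=O)ccc1O | target

**Step count and risks**

Total step count: 9. Longest linear sequence: 8 steps (steps 1, 2, 3, 5, 6, 7, 8, 9 from compound 1); step 4 is a one-step branch from vanillin.

Steps most likely to fail:

1. Step 6. The ester-bearing alkene may be too electron-poor for iodine activation, so that methanol adds or the phenoxide re-lactonises instead of closing on the benzylic carbon, or the 3-iodo intermediate may be slow to lose HI. The fallback sets out from 9 and oxidises the alkene before the ring is opened. Pyridinium tribromide in CH2Cl2 at 0 °C should add bromine across the exocyclic double bond to give methyl 3-{3-bromo-3-[bromo(3-methoxy-4-(methoxymethoxy)phenyl)methyl]-7-methoxy-2-oxo-2,3-dihydro-1-benzofuran-5-yl}propanoate F1. NaOMe in MeOH–THF should then open the lactone, the phenoxide should displace the benzylic bromide in a 5-exo-tet Williamson closure, and base-induced loss of HBr from C3 should aromatise the ring. The fallback comes back to the route at 11.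

2. Step 1. Ortho attack on a para-blocked phenoxide is slow, and Cannizzaro disproportionation of glyoxylate may use up the electrophile before conversion is useful. The fallback sets out from 1 and brings in the two-carbon unit by a sigmatropic shift:
   - Fischer esterification (MeOH, H2SO4) should give methyl 3-(4-hydroxy-3-methoxyphenyl)propanoate F2.
   - Allyl bromide with K2CO3 in acetone should give methyl 3-[4-(allyloxy)-3-methoxyphenyl]propanoate F3.
   - Aromatic Claisen rearrangement (N,N-diethylaniline, 200 °C) should deliver the allyl group to the only free ortho carbon and give methyl 3-(3-allyl-4-hydroxy-5-methoxyphenyl)propanoate F4.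
   - Ozonolysis stopped at the alkene end-point (O3, CH2Cl2–MeOH, −78 °C; Me2S) should give the arylacetaldehyde, which closes onto the phenol as the lactol methyl 3-(2-hydroxy-7-methoxy-2,3-dihydro-1-benzofuran-5-yl)propanoate F5.
   - Oxidation of the lactol with PhI(OAc)2 and catalytic TEMPO in CH2Cl2 should give the lactone.

   The fallback comes back to the route at 6, so steps 2 and 3 are bypassed as well.

3. Step 5. The amine catalyst may open the aryl lactone, and the electron-rich aldehyde may condense sluggishly, so that 6 is consumed by aminolysis or self-condensation. The fallback sets out from 6 and separates enolisation, C–C bond formation and dehydration. TBSOTf and Et3N in CH2Cl2 at 0 °C should give the silyl ketene acetal methyl 3-{2-[(tert-butyldimethylsilyl)oxy]-7-methoxy-1-benzofuran-5-yl}propanoate F6. Mukaiyama aldol addition to 8 (BF3·OEt2, CH2Cl2, −78 °C) should give the carbinol methyl 3-{3-[hydroxy(3-methoxy-4-(methoxymethoxy)phenyl)methyl]-7-methoxy-2-oxo-2,3-dihydro-1-benzofuran-5-yl}propanoate F7. Mesylation and elimination (MsCl, Et3N, CH2Cl2, 0 °C to rt) should give the arylidene lactone. The fallback comes back to the route at 9.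

Further compounds
F1 | step 6 | methyl 3-{3-bromo-3-[bromo(3-methoxy-4-(methoxymethoxy)phenyl)methyl]-7-methoxy-2-oxo-2,3-dihydro-1-benzofuran-5-yl}propanoate (racemic, mixture of diastereomers) | COC(=O)CCc1cc(OC)c2OC(=O)C(Br)(C(Br)c3ccc(OCOC)c(OC)c3)c2c1
F2 | step 1 | methyl 3-(4-hydroxy-3-methoxyphenyl)propanoate | COC(=O)CCc1ccc(O)c(OC)c1
F3 | step 1 | methyl 3-[4-(allyloxy)-3-methoxyphenyl]propanoate | COC(=O)CCc1ccc(OCC=C)c(OC)c1
F4 | step 1 | methyl 3-(3-allyl-4-hydroxy-5-methoxyphenyl)propanoate | COC(=O)CCc1cc(CC=C)c(O)c(OC)c1
F5 | step 1 | methyl 3-(2-hydroxy-7-methoxy-2,3-dihydro-1-benzofuran-5-yl)propanoate (racemic lactol) | COC(=O)CCc1cc(OC)c2OC(O)Cc2c1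
F6 | step 5 | methyl 3-{2-[(tert-butyldimethylsilyl)oxy]-7-methoxy-1-benzofuran-5-yl}propanoate | COC(=O)CCc1cc(OC)c2oc(O[Si](C)(C)C(C)(C)C)cc2c1
F7 | step 5 | methyl 3-{3-[hydroxy(3-methoxy-4-(methoxymethoxy)phenyl)methyl]-7-methoxy-2-oxo-2,3-dihydro-1-benzofuran-5-yl}propanoate (racemic, mixture of diastereomers) | COC(=O)CCc1cc(OC)c2OC(=O)C(C(O)c3ccc(OCOC)c(OC)c3)c2c1
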